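**The vessel.** A closed, stirred vessel holds solid substrate that passes into solution, where dissolved substrate meets partner and gives product.

| flask | solid substrate | partner | remark | time |
|---|---|---|---|---|
| maple | 0.050 M | 0.17 M | run made earlier |  |
| elm | 0.050 M | 0.28 M | run made earlier |  |
| flask | 0.050 M | 0.125 M |  | 5.0 h |

- maple (time / h: product / %, dissolved substrate / %): 0.500: 13, 21; 1.50: 31, 28; 3.00: 41, 37; 4.00: 46, 33; 6.00: 53, 36
- elm (time / h: product / %, dissolved substrate / %): 0.500: 12, 21; 0.833: 20, 26; 1.50: 34, 32; 3.00: 47, 34; 6.00: 55, 36

(each reading ± 1.5 percentage points)

- solid substrate is a solid; its amount is given per volume of the solution
- the numbers in the tables scatter with a standard deviation of 1.5 percentage points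
- at the start none of the solid substrate is in solution
- dissolved substrate means what is dissolved; the solid is not counted in it

* the product standing at 5.0 h, as a percentage of the solid substrate charged
* concentration of dissolved substrate in solution at 30 min, in percent of saturation
* the change that raises the amount of product at 5.0 h, in percent of the solid substrate charged most ("none" if none brings more than 2 percentage points) (Wednesday's / Tuesday's / Friday's / none)
* amount of product at 5.0 h, in percent of the solid substrate charged, after Tuesday's

- Wednesday's: doubling the amount of partner, all else as stated
- Tuesday's: doubling the dissolution coefficient of the solid substrate, all else as stated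
- Friday's: doubling the solubility of the solid substrate, all else as stated

**Bench rule.** With partner in excess, its level is taken as steady, so product should gain per hour in step with dissolved substrate (the pseudo-first-order view). The flask, at 2.50 equivalents of partner, looks safe by that rule. In the maple run, product at the last reading has bound just 15.6 % of the partner charged, so the rule expects a steady pull.

**The border.** The readings disagree. In the maple run, the hourly gain per unit of dissolved substrate reads 0.735 h⁻¹ early and 0.101 h⁻¹ late, a drop by a factor of about 7.28 as read from scattered readings. Meanwhile elm, with 1.65 times the partner, ends at 55 % against 53 %. So the rule stops here, and a molar amount serves better: the product reach, the product standing midway through maple's last two readings, 0.0248 M. My own reckoning divides it by the charge and gives 49.5 % for the flask, or a little under, since the flask has less partner.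

**The forecast.** It gives 50 %, 55 % of saturation, Friday's as the best change, and 51 % after Tuesday's, holding that “Doubling solubility raises dissolved substrate”.

**The result.** The flask gives 45.4 % and 62.1 % of saturation. Friday's is best, with a gain of 21 percentage points, and Tuesday's gives 52.3 %.

    2 partner → homo dimer (k = 0.00287 M⁻¹ s⁻¹)
    dissolved substrate + partner → product (k = 0.00525 M⁻¹ s⁻¹)
    solid substrate ⇌ dissolved substrate, rate k3*(cs3 - [dissolved substrate]) while solid is left; crystals form when [dissolved substrate] > cs3 (solubility = 18.0 mM, k = 8.20 × 10⁻⁴ s⁻¹)

**Why a reach.** The flask's 0.0227 M of product lies under the reach. The flask's product falls short of the charge for two reasons acting together, each a part of the story: partner passes into homo dimer, and dissolved substrate has a low solubility, which also sets how fast it dissolves. Without the homo dimer step, product reaches 99.7 %; without the solubility limit, a part of the story, 82.5 %. At 2.50 h the flask keeps 8.85 % of its charged partner. For the neighbour with 0.013 M of solid substrate, the reach read from maple is 1.91 times the charge, so it sets no cap below the charge there. The computed neighbour gives 85.2 %.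

(The readings were generated by integration on assumed constants, and the scatter is random.)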